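No rate constant is available yet, so the flasks are read through a count that needs none: target made per catalyst charged, bound and free read together.

| flask | substrate | coupling partner | free catalyst | time |
|---|---|---|---|---|
| alder | 120 mM | 120 mM | 6.00 mM |  |
| ash | 72.0 mM | 72.0 mM | 6.00 mM |  |
| larch | 120 mM | 60.0 mM | 6.00 mM |  |
| elm | 120 mM | 120 mM | 12.0 mM |  |
| birch | 120 mM | 60.0 mM | 2.00 mM | 19 h |

| alder run: time / h | alder run: [target] / mM | ash run: time / h | ash run: [target] / mM | larch run: time / h | larch run: [target] / mM | elm run: time / h | elm run: [target] / mM |
|---|---|---|---|---|---|---|---|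
| 0.84 | 4.3 | 0.84 | 2.7 | 0.84 | 3.5 | 0.84 | 6.6 |
| 2.6 | 12.2 | 2.6 | 10.0 | 2.6 | 11.3 | 2.6 | 24.1 |
| 4.9 | 23.3 | 4.9 | 17.0 | 4.9 | 16.6 | 4.9 | 43.6 |
| 7.8 | 33.2 | 7.8 | 24.7 | 7.8 | 22.7 | 7.8 | 59.9 |
| 11 | 40.0 | 11 | 28.6 | 11 | 25.9 | 11 | 69.5 |
| 15 | 46.6 | 15 | 32.5 | 15 | 28.4 | 15 | 74.1 |
| 19 | 48.3 | 19 | 31.8 | 19 | 29.0 | 19 | 75.3 |

(readings scatter by 0.6 mM)

- Overall: substrate + coupling partner -> target, with free catalyst as catalyst.
- Constant volume, constant temperature.
- Bound and free are read together.
- An order is taken over about fifteen percent of the charge, up and down.

- apparent order in [free catalyst] of the starting rate, round the charge of the alder run (the rate where two percent of its substrate have turned into target)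
- apparent order in [substrate] of the starting rate, round the charge of the alder run (the rate where two percent of its substrate have turned into target) (one fixed amount of target, the same in the runs compared)
- target in the birch run at 19 h, as a share of the substrate charged

Birch has the substrate and coupling partner of larch, 120 mM and 60.0 mM, with a third of its catalyst. In both, the coupling partner is charged at less than the substrate and is the limiting reagent.

In the first hours, target follows catalyst: at 2.6 h, elm, with twice the catalyst of alder, holds twice its target. Larch has by then averaged 4.35 mM h⁻¹.

In the middle, between 7.8 h and 11 h, larch gains 1.00 mM h⁻¹, a quarter of that early rate. Subtracting its target from the charge leaves at most 34.1 mM of the 60.0 mM of coupling partner.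

At the end, from 15 h to 19 h, larch gains 0.600 mM, the size of the scatter of one reading, and stands at 29.0 mM. From one charge, elm ends higher than alder, 75.3 mM against 48.3 mM, so the end point moves with catalyst. That suggests counting the end per catalyst:

turnovers in larch = 29.0 mM / 6.00 mM = 4.83

This count, target per catalyst charged at 19 h, is the turnover number. My own reckoning carries it to birch:

target in birch = 4.83 × 2.00 mM = 9.67 mM, or 8.06% of the substrate

Alder reaches 8.05 turnovers and elm 6.27, fewer with more catalyst on one charge. I therefore place birch somewhat above that figure.

The forecast gives 0.95 for the catalyst order, 0.35 for the substrate order and 13% for birch, higher than my figure. It calls its substrate order indirect, since “no run changes substrate alone”.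

The flask runs by these steps:

    free catalyst + substrate → catalyst-substrate complex (115.2 M⁻¹ h⁻¹)
    catalyst-substrate complex + coupling partner → loaded catalyst (58.32 M⁻¹ h⁻¹)
    loaded catalyst → target + free catalyst (1.292 h⁻¹)
    coupling partner → lost reagent (0.07884 h⁻¹)
    catalyst-substrate complex → spent catalyst + substrate (0.2812 h⁻¹)

Birch gives 9.88%, with orders of 0.97 in catalyst and 0.079 in substrate, the latter lower than the forecast's 0.35. Larch, with half the coupling partner of alder, keeps 0.81 of its rate at the same amount of target. Birch reaches 5.93 turnovers against 4.83 in larch, a ratio of 1.23 for a third of the catalyst. Alder, at half the catalyst of elm, reaches a turnover count 1.28 times that of elm.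

(Readings and results stem from a simulated flask with constants of no real substance.)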